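**Plan**

1. Retrosynthesis: the eight aryl methyl ethers come off last. The seven-membered ring is cut at the bond between the bridge methine (the CH bearing the 2,4-dioxygenated phenyl ring) and the fused resorcinol ring (Friedel–Crafts). The bond from C4 of the central benzene (ring B) to the bridge CH2 is cut to an aryl triflate and 1-ethenyl-2,4-dimethoxybenzene (Heck).
2. Enabling feature, in benzodifuran numbering (O1, C2, C3, C3a, C4, C4a, C5, C6, O7, C7a, C8, C8a): the O–CH carbons C2 and C6 of the two dihydrofuran rings each carry a 4-oxygenated phenyl ring trans to the aryl group on C3 or C5, and before the seven-membered ring exists a twofold axis through C4 and C8 of ring B exchanges the two halves. The C2–aryl and C6–aryl bonds are therefore cut together, to a C2-symmetric bis-lactol and two molecules of anisole.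
3. The bis-lactol goes back through a twofold Nef reaction and a twofold rhodium-catalysed arylation (C3–aryl and C5–aryl bonds) to a bis(nitroalkene), and from there by a twofold Henry condensation to diformylphloroglucinol.
4. Forward order: ring B (phloroglucinol) is formylated, differentiated and triflated; the two nitroethenyl arms are built and arylated; both dihydrofuran rings close as lactols; both 4-methoxyphenyl groups are attached; the styryl arm is joined at C4; the seven-membered ring closes last, before global demethylation.
5. Stereochemistry: C3 and C5 by catalyst control (chiral diene–rhodium, both R); C2 and C6 by substrate control in the arylation (anti to the C3/C5 aryl, trans, both R); the bridge methine (R) by substrate control in the seven-membered ring closure.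

Key step: step 8

Assumption: the enantiomer of the chiral diene named in step 5 is taken to direct the aryl group to the Re face of each alkene carbon bonded to ring B; if a model nitrostyrene shows the opposite sense, the mirror-image ligand is used and nothing else changes.
Assumption: lactol 13 is carried forward as its mixture of anomers, since both lactol carbons become planar in step 8; the trans,trans anomer is the one drawn.

**Step 1**
Reactants: 1 phloroglucinol (benzene-1,3,5-triol)
Product: 3 2,4,6-trihydroxybenzene-1,3-dicarbaldehyde, via bis(iminium) dichloride 2 (not isolated)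
Conditions: POCl3 (2.2 equiv), DMF (2.2 equiv), 1,4-dioxane, 0 °C to rt; then H2O, rt
Reagents that add atoms: N,N-dimethylformamide, CN(C)C=O; water, O
Why: Twofold Vilsmeier–Haack formylation of the very electron-rich triphenol by the chloroiminium ion from DMF and POCl3 should stop at the 2,4-disubstituted stage with about two equivalents of reagent because each iminium group deactivates the ring, and water then hydrolyses the bis(iminium) salt to the dialdehyde.

**Step 2**
Reactants: 3 2,4,6-trihydroxybenzene-1,3-dicarbaldehyde
Product: 4 2-hydroxy-4,6-bis(methoxymethoxy)benzene-1,3-dicarbaldehyde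
Conditions: MOMCl (2.1 equiv), i-Pr2NEt, CH2Cl2, 0 °C
Reagents that add atoms: chloromethyl methyl ether, COCCl
Why: Base-mediated O-alkylation (methoxymethyl ether formation) should take place at the two hydroxyls that each lie para to one formyl group, which are the more acidic and less hindered ones, while the hydroxyl held between both formyl groups by hydrogen bonding is left free.

**Step 3**
Reactants: 4 2-hydroxy-4,6-bis(methoxymethoxy)benzene-1,3-dicarbaldehyde
Product: 5 2,6-diformyl-3,5-bis(methoxymethoxy)phenyl trifluoromethanesulfonate
Conditions: Tf2O, pyridine, CH2Cl2, −10 °C to rt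
Reagents that add atoms: trifluoromethanesulfonic anhydride, O=S(=O)(OS(=O)(=O)C(F)(F)F)C(F)(F)F
Why: O-Triflation of the one remaining phenol with Tf2O and pyridine is a standard sulfonylation of a chelated ortho-formyl phenol and turns the oxygen on the future C4 into the leaving group for the later palladium coupling.

**Step 4**
Reactants: 5 2,6-diformyl-3,5-bis(methoxymethoxy)phenyl trifluoromethanesulfonate; 6 nitromethane
Product: 7 3,5-bis(methoxymethoxy)-2,6-bis[(E)-2-nitroethenyl]phenyl trifluoromethanesulfonate
Conditions: MeNO2 (20 equiv), NH4OAc (0.5 equiv), no co-solvent, 80 °C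
Reagents that add atoms: nitromethane (the second equivalent of 6), C[N+](=O)[O-]
Why: Twofold Henry condensation (nitroaldol addition and loss of water), in which each of the two formyl groups takes up one molecule of nitromethane under ammonium acetate catalysis, gives the conjugated E nitroalkenes, and the medium is free of strong acid and strong base so that the MOM acetals and the triflate should be retained.

**Step 5**
Reactants: 7 3,5-bis(methoxymethoxy)-2,6-bis[(E)-2-nitroethenyl]phenyl trifluoromethanesulfonate; 8 3,5-dimethoxyphenylboronic acid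
Product: 9 2,6-bis[(1R)-1-(3,5-dimethoxyphenyl)-2-nitroethyl]-3,5-bis(methoxymethoxy)phenyl trifluoromethanesulfonate
Conditions: [RhCl(C2H4)2]2 (5 mol %), (3aR,6aR)-3,6-diphenyl-1,3a,4,6a-tetrahydropentalene (11 mol %), 8 (5 equiv), KOH (aq., 20 mol %), 1,4-dioxane/H2O 10:1, 40 °C
Reagents that add atoms: 3,5-dimethoxyphenylboronic acid (the second equivalent of 8), COc1cc(OC)cc(B(O)O)c1
Why: Rhodium-catalysed asymmetric conjugate arylation (Hayashi–Miyaura reaction) of β-aryl nitroalkenes is well established with chiral diene ligands; one aryl group is delivered to each of the two nitroalkenes, the aryl–rhodium species formed by transmetalation adds to the Re face of each alkene carbon bonded to ring B under catalyst control, which sets both benzylic centres as R, and because two independent additions are needed most stereochemical errors should end up in a separable meso isomer.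

**Step 6**
Reactants: 9 2,6-bis[(1R)-1-(3,5-dimethoxyphenyl)-2-nitroethyl]-3,5-bis(methoxymethoxy)phenyl trifluoromethanesulfonate
Product: 10 2,6-bis[(1R)-1-(3,5-dimethoxyphenyl)-2-nitroethyl]-3,5-dihydroxyphenyl trifluoromethanesulfonate
Conditions: HCl (3 M aq.), MeOH/THF, 45 °C
Reagents that add atoms: none
Why: Acid-catalysed acetal exchange removes both MOM groups as dimethoxymethane while the nitro groups, the triflate, the aryl methyl ethers and the two benzylic stereocentres are inert to dilute HCl in methanol.

**Step 7**
Reactants: 10 2,6-bis[(1R)-1-(3,5-dimethoxyphenyl)-2-nitroethyl]-3,5-dihydroxyphenyl trifluoromethanesulfonate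
Product: 13 (3R,5R)-3,5-bis(3,5-dimethoxyphenyl)-2,6-dihydroxy-2,3,5,6-tetrahydrobenzo[1,2-b:5,4-b']difuran-4-yl trifluoromethanesulfonate, via tetrasodium bis-nitronate 11 (not isolated), via open-chain dialdehyde 12 (not isolated)
Conditions: NaOMe (4.5 equiv), MeOH, 0 °C, 15 min; then added to TiCl3 (20% aq., 9 equiv), NH4OAc buffer (pH about 5), 0 °C to rt
Reagents that add atoms: water, O
Why: Reductive Nef reaction in which TiCl3 reduces each nitronate to an N-unsubstituted imine that water hydrolyses near pH 5, after which each aldehyde is trapped at once by the ortho phenol as a five-membered cyclic hemiacetal, so that the enolisable diarylacetaldehyde is never free for long and C3 and C5 should keep their configuration; the two new lactol carbons form as an anomeric mixture that does not matter because they become planar in the next step.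

**Step 8**
Reactants: 13 (3R,5R)-3,5-bis(3,5-dimethoxyphenyl)-2,6-dihydroxy-2,3,5,6-tetrahydrobenzo[1,2-b:5,4-b']difuran-4-yl trifluoromethanesulfonate; 14 anisole
Product: 15 (2R,3R,5R,6R)-3,5-bis(3,5-dimethoxyphenyl)-2,6-bis(4-methoxyphenyl)-2,3,5,6-tetrahydrobenzo[1,2-b:5,4-b']difuran-4-yl trifluoromethanesulfonate
Conditions: BF3·OEt2 (4 equiv), anisole (100 equiv), CH2Cl2, −40 °C to 0 °C; 13 added over 2 h, final concentration 0.01 M
Reagents that add atoms: anisole (the second equivalent of 14), COc1ccccc1
Why: BF3·OEt2 turns each lactol hydroxyl into a leaving group and the ring oxygen (O1 or O7) expels it to give a planar 2,3-dihydrobenzofuran-2-ylium (cyclic oxocarbenium) ion, which one molecule of anisole attacks through its para carbon, and loss of a proton from the arenium ion completes an intermolecular Friedel–Crafts arylation at C2 and then, with a second molecule of anisole, at C6. The closest known reaction type is the Lewis acid C-arylation of lactols and cyclic acetals by electron-rich arenes, as used for C-aryl glycosides and 2-aryl cyclic ethers. No ring is closed in this step; the two dihydrofuran rings are already present and only the C2–aryl and C6–aryl bonds are formed. The new stereocentres C2 and C6 are set by substrate control, since the 3,5-dimethoxyphenyl group on C3 or C5 blocks one face of the neighbouring cation and anisole enters anti to it, which gives the 2,3-trans and 5,6-trans relationships and, with (3R,5R) fixed, the (2R,6R) configuration; should a C2–O bond ionise again, the 4-methoxybenzylic cation is re-closed by the phenol oxygen to the more stable trans ring, so the expected outcome is also the thermodynamic one. The step needs arylation to outrun loss of the C3 or C5 proton, which would aromatise the ring to a benzofuran, and to outrun alkylation of the dimethoxyphenyl rings of a second substrate molecule: low temperature, a non-basic medium, a hundredfold excess of anisole and slow addition of 13 at high dilution are chosen for this, while the bulk of the cation favours para over ortho attack. The twofold axis makes the two ends equivalent, so one set of conditions serves both.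

**Step 9**
Reactants: 15 (2R,3R,5R,6R)-3,5-bis(3,5-dimethoxyphenyl)-2,6-bis(4-methoxyphenyl)-2,3,5,6-tetrahydrobenzo[1,2-b:5,4-b']difuran-4-yl trifluoromethanesulfonate; 16 1-ethenyl-2,4-dimethoxybenzene
Product: 17 (2R,3R,5R,6R)-4-[(E)-2-(2,4-dimethoxyphenyl)ethenyl]-3,5-bis(3,5-dimethoxyphenyl)-2,6-bis(4-methoxyphenyl)-2,3,5,6-tetrahydrobenzo[1,2-b:5,4-b']difuran
Conditions: Pd(OAc)2 (10 mol %), XPhos (20 mol %), Cy2NMe (2 equiv), LiCl, DMF, 110 °C
Reagents that add atoms: none
Why: Mizoroki–Heck reaction in which zerovalent palladium carrying a bulky electron-rich phosphine inserts into the hindered C4–OTf bond, the arylpalladium adds to the terminal carbon of the styrene and β-hydride elimination gives the E stilbene; the stereocentres are remote from the reacting site and are not touched.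

**Step 10**
Reactants: 17 (2R,3R,5R,6R)-4-[(E)-2-(2,4-dimethoxyphenyl)ethenyl]-3,5-bis(3,5-dimethoxyphenyl)-2,6-bis(4-methoxyphenyl)-2,3,5,6-tetrahydrobenzo[1,2-b:5,4-b']difuran
Product: 18 octa-O-methyl ether of the target (all five stereocentres R)
Conditions: TFA (10 equiv), CH2Cl2, −20 °C to rt
Reagents that add atoms: none
Why: Intramolecular Friedel–Crafts alkylation started by protonation of the stilbene at the carbon bonded to C4, which gives the cation stabilised by the 2,4-dimethoxyphenyl ring, and one of the two symmetry-equivalent 3,5-dimethoxyphenyl rings attacks it through the carbon that is ortho to one methoxy group and para to the other to close the seven-membered ring; the new methine centre is set by substrate control, since the trans-fused dihydrofuran fixes the fold of the forming ring and the 2,4-dimethoxyphenyl group should take the pseudo-equatorial position on the face of the seven-membered ring opposite to C6, which corresponds to R, and the acid-reversibility of this benzylic bond allows correction towards that more stable isomer.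

**Step 11**
Reactants: 18 octa-O-methyl ether of the target
Product: 19 the target CNP0154047.1
Conditions: BBr3 (24 equiv), CH2Cl2, −78 °C to rt; then MeOH, H2O
Reagents that add atoms: none
Why: Exhaustive cleavage of the eight aryl methyl ethers by BBr3 (Lewis acid–base complexation followed by bromide attack on each methyl group) frees all phenols, and the benzylic ring C–O bonds should survive at low temperature or, if they ionise, re-close to the same trans rings, so no stereocentre is expected to change.

**Compound list**

1 | phloroglucinol | Oc1cc(O)cc(O)c1 | starting material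
2 | bis(iminium) dichloride of 2,4-bis(dimethyliminiomethyl)phloroglucinol | C[N+](C)=Cc1c(O)cc(O)c(C=[N+](C)C)c1O.[Cl-].[Cl-] | intermediate
3 | 2,4,6-trihydroxybenzene-1,3-dicarbaldehyde (2,4-diformylphloroglucinol) | O=Cc1c(O)cc(O)c(C=O)c1O | intermediate
4 | 2-hydroxy-4,6-bis(methoxymethoxy)benzene-1,3-dicarbaldehyde | COCOc1cc(OCOC)c(C=O)c(O)c1C=O | intermediate
5 | 2,6-diformyl-3,5-bis(methoxymethoxy)phenyl trifluoromethanesulfonate | COCOc1cc(OCOC)c(C=O)c(OS(=O)(=O)C(F)(F)F)c1C=O | intermediate
6 | nitromethane | C[N+](=O)[O-] | starting material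
7 | 3,5-bis(methoxymethoxy)-2,6-bis[(E)-2-nitroethenyl]phenyl trifluoromethanesulfonate | COCOc1cc(OCOC)c(/C=C/[N+](=O)[O-])c(OS(=O)(=O)C(F)(F)F)c1/C=C/[N+](=O)[O-] | intermediate
8 | 3,5-dimethoxyphenylboronic acid | COc1cc(OC)cc(B(O)O)c1 | starting material
9 | 2,6-bis[(1R)-1-(3,5-dimethoxyphenyl)-2-nitroethyl]-3,5-bis(methoxymethoxy)phenyl trifluoromethanesulfonate | COCOc1cc(OCOC)c([C@H](C[N+](=O)[O-])c2cc(OC)cc(OC)c2)c(OS(=O)(=O)C(F)(F)F)c1[C@H](C[N+](=O)[O-])c1cc(OC)cc(OC)c1 | intermediate
10 | 2,6-bis[(1R)-1-(3,5-dimethoxyphenyl)-2-nitroethyl]-3,5-dihydroxyphenyl trifluoromethanesulfonate | Oc1cc(O)c([C@H](C[N+](=O)[O-])c2cc(OC)cc(OC)c2)c(OS(=O)(=O)C(F)(F)F)c1[C@H](C[N+](=O)[O-])c1cc(OC)cc(OC)c1 | intermediate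
11 | tetrasodium salt of 10 (both nitro groups as nitronates, both phenols as phenoxides) | [Na+].[Na+].[Na+].[Na+].[O-]c1cc([O-])c([C@H](C=[N+]([O-])[O-])c2cc(OC)cc(OC)c2)c(OS(=O)(=O)C(F)(F)F)c1[C@H](C=[N+]([O-])[O-])c1cc(OC)cc(OC)c1 | intermediate
12 | 2,6-bis[(1R)-1-(3,5-dimethoxyphenyl)-2-oxoethyl]-3,5-dihydroxyphenyl trifluoromethanesulfonate (open-chain dialdehyde) | Oc1cc(O)c([C@H](C=O)c2cc(OC)cc(OC)c2)c(OS(=O)(=O)C(F)(F)F)c1[C@H](C=O)c1cc(OC)cc(OC)c1 | intermediate
13 | (3R,5R)-3,5-bis(3,5-dimethoxyphenyl)-2,6-dihydroxy-2,3,5,6-tetrahydrobenzo[1,2-b:5,4-b']difuran-4-yl trifluoromethanesulfonate (mixture of lactol anomers; the 2R,3R,5R,6R trans,trans anomer is drawn) | O[C@@H]1Oc2cc3c(c(OS(=O)(=O)C(F)(F)F)c2[C@H]1c1cc(OC)cc(OC)c1)[C@@H](c1cc(OC)cc(OC)c1)[C@H](O)O3 | intermediate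
14 | anisole | COc1ccccc1 | starting material
15 | (2R,3R,5R,6R)-3,5-bis(3,5-dimethoxyphenyl)-2,6-bis(4-methoxyphenyl)-2,3,5,6-tetrahydrobenzo[1,2-b:5,4-b']difuran-4-yl trifluoromethanesulfonate | COc1ccc([C@@H]2Oc3cc4c(c(OS(=O)(=O)C(F)(F)F)c3[C@H]2c2cc(OC)cc(OC)c2)[C@@H](c2cc(OC)cc(OC)c2)[C@H](c2ccc(OC)cc2)O4)cc1 | intermediate
16 | 1-ethenyl-2,4-dimethoxybenzene | COc1ccc(C=C)c(OC)c1 | starting material
17 | (2R,3R,5R,6R)-4-[(E)-2-(2,4-dimethoxyphenyl)ethenyl]-3,5-bis(3,5-dimethoxyphenyl)-2,6-bis(4-methoxyphenyl)-2,3,5,6-tetrahydrobenzo[1,2-b:5,4-b']difuran | COc1ccc([C@@H]2Oc3cc4c(c(/C=C/c5ccc(OC)cc5OC)c3[C@H]2c2cc(OC)cc(OC)c2)[C@@H](c2cc(OC)cc(OC)c2)[C@H](c2ccc(OC)cc2)O4)cc1 | intermediate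
18 | octa-O-methyl ether of the target: ring B carries one trans-2-(4-methoxyphenyl)-3-(3,5-dimethoxyphenyl)dihydrofuran (2R,3R) and a second trans-dihydrofuran (2R,3R) whose C3 aryl group is a dimethoxy-substituted benzene ring fused into a seven-membered ring that is completed by the CH2 on C4 of ring B and an (R)-CH bearing 2,4-dimethoxyphenyl | COc1ccc([C@@H]2Oc3cc4c5c(c3[C@H]2c2cc(OC)cc(OC)c2)C[C@H](c2ccc(OC)cc2OC)c2c(OC)cc(OC)cc2[C@H]5[C@H](c2ccc(OC)cc2)O4)cc1 | intermediate
19 | CNP0154047.1: the octaphenol of the same skeleton, both dihydrofuran rings trans (2R,3R), bridge methine R | Oc1ccc([C@@H]2Oc3cc4c5c(c3[C@H]2c2cc(O)cc(O)c2)C[C@H](c2ccc(O)cc2O)c2c(O)cc(O)cc2[C@H]5[C@H](c2ccc(O)cc2)O4)cc1 | target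

**Step count and risks**

Total step count: 11. Longest linear sequence: 11 steps (1 to 19).

Steps most likely to fail:

Step 8. After ionisation of the lactol, loss of the proton at C3 or C5 (aromatisation of the dihydrofuran to a benzofuran, with loss of the stereocentre) or Friedel–Crafts attack by the more electron-rich dimethoxyphenyl rings of a second molecule may outpace capture by anisole. The fallback sets out from 13. Treatment with 4-MeOC6H4MgBr pre-mixed with CeCl3 in THF at −78 °C should open each lactol to its phenoxide aldehyde and add the aryl group to the carbonyl, giving the bis(benzylic alcohol) 2,6-bis[(1R)-1-(3,5-dimethoxyphenyl)-2-hydroxy-2-(4-methoxyphenyl)ethyl]-3,5-dihydroxyphenyl trifluoromethanesulfonate F1 as a mixture of carbinol epimers; the cerium reagent is chosen to suppress enolisation of the aldehyde. Catalytic p-TsOH in CH2Cl2 at 0 °C should then ionise each 4-methoxybenzylic alcohol, and the neighbouring phenol closes the five-membered ring anti to the C3 or C5 aryl group (cyclodehydration), which returns to the route at 15. Here the C2–aryl and C6–aryl bonds come from a carbonyl addition and the rings close through the O–C bonds.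

Step 7. Loss of configurational purity at C3 and C5 through imine–enamine or aldehyde–enol tautomerism before the hemiacetal closes, acid-induced dehydration of the lactol, or cleavage of the triflate by methoxide during nitronate formation may lower the quality of 13. The fallback sets out from 10. Nitrite-mediated oxidation of the primary nitro groups (NaNO2, AcOH, DMSO, 35 °C) should give the bis(carboxylic acid) (2R,2'R)-2,2'-[4,6-dihydroxy-2-(trifluoromethanesulfonyloxy)-1,3-phenylene]bis[2-(3,5-dimethoxyphenyl)acetic acid] F2 under acidic conditions that do not enolise the benzylic centres. Catalytic p-TsOH in warm toluene should close both lactones to (3R,5R)-3,5-bis(3,5-dimethoxyphenyl)-2,6-dioxo-2,3,5,6-tetrahydrobenzo[1,2-b:5,4-b']difuran-4-yl trifluoromethanesulfonate F3, which is kept away from base because its C3 and C5 protons are acidic. Reduction with i-Bu2AlH (2.2 equiv) in CH2Cl2 at −78 °C stops at the lactol and returns to the route at 13.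

Step 9. Oxidative addition and alkene insertion at the triflate carbon, which is flanked by two aryl-bearing benzylic carbons, may be slow, so that reduction of the triflate or insertion with the wrong regiochemistry competes. The fallback sets out from 16. Cross-metathesis with 2-ethenyl-4,4,5,5-tetramethyl-1,3,2-dioxaborolane (second-generation Grubbs catalyst, CH2Cl2, 40 °C) should give 2-[(E)-2-(2,4-dimethoxyphenyl)ethenyl]-4,4,5,5-tetramethyl-1,3,2-dioxaborolane F4. Suzuki–Miyaura coupling of this boronate with triflate 15 (Pd(OAc)2, SPhos, K3PO4, toluene/H2O, 90 °C) forms the same C4–alkenyl bond with the E geometry and the regiochemistry already fixed in the boron reagent, and returns to the route at 17.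

**Further compounds**

F1 | step 8 | 2,6-bis[(1R)-1-(3,5-dimethoxyphenyl)-2-hydroxy-2-(4-methoxyphenyl)ethyl]-3,5-dihydroxyphenyl trifluoromethanesulfonate (carbinol epimers) | COc1ccc(C(O)[C@H](c2cc(OC)cc(OC)c2)c2c(O)cc(O)c([C@H](C(O)c3ccc(OC)cc3)c3cc(OC)cc(OC)c3)c2OS(=O)(=O)C(F)(F)F)cc1
F2 | step 7 | (2R,2'R)-2,2'-[4,6-dihydroxy-2-(trifluoromethanesulfonyloxy)-1,3-phenylene]bis[2-(3,5-dimethoxyphenyl)acetic acid] | OC(=O)[C@H](c1cc(OC)cc(OC)c1)c1c(O)cc(O)c([C@H](C(O)=O)c2cc(OC)cc(OC)c2)c1OS(=O)(=O)C(F)(F)F
F3 | step 7 | (3R,5R)-3,5-bis(3,5-dimethoxyphenyl)-2,6-dioxo-2,3,5,6-tetrahydrobenzo[1,2-b:5,4-b']difuran-4-yl trifluoromethanesulfonate | O=C1Oc2cc3c(c(OS(=O)(=O)C(F)(F)F)c2[C@H]1c1cc(OC)cc(OC)c1)[C@@H](c1cc(OC)cc(OC)c1)C(=O)O3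
F4 | step 9 | 2-[(E)-2-(2,4-dimethoxyphenyl)ethenyl]-4,4,5,5-tetramethyl-1,3,2-dioxaborolane | COc1ccc(/C=C/B2OC(C)(C)C(C)(C)O2)c(OC)c1
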